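**Retrosynthetic overview**
1. Target ⇐ late adjustments on the finished skeleton: SeO2 oxidation of the C5 isopropenyl methyl to the enal, angeloylation of 9-OH, Luche reduction at C6, 9-OH-directed epoxidation of the C10 vinyl.
2. Key step: the γ-lactone is closed purely by C–O bond formation, through a diol-tethered selenite allylic C–H oxidation of the C7 isopropenyl followed by oxidative lactonisation onto 8-OH.
3. The keto-diol needed for this comes from a C9 ketone by enolate hydroxylation (C8–O), hydride reduction (C9), ketal hydrolysis and C5 equilibration.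
4. All carbon is attached to a quinone monoketal by two conjugate additions: Rh-catalysed asymmetric isopropenyl addition at C7, then Cu-catalysed isopropenyl addition at C5 with C10 methylation.
5. The carbocycle is the arene ring of 5-methoxysalicylaldehyde (Wittig, then PhI(OAc)2/MeOH dearomatisation). Ring order: carbocycle (from the arene) → lactone → oxirane.

Assumption: the target is the open 6-hydroxy-15-al form as drawn; locants are elemane locants (ring C5–C10; C10 bears CH3 and C1–C2; C5 bears C4(=C3)–C15; C7 bears C11(=C13)–C12), β is the face of the C10 methyl, and the ligand antipodes named in steps 3 and 9 are those taken to give the drawn configuration.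

**Step 1**
Reactants: 1 2-hydroxy-5-methoxybenzaldehyde
Product: 2 4-methoxy-2-vinylphenol
Conditions: Ph3PCH3Br (2.3 equiv), KOt-Bu (2.3 equiv), THF, 0 °C → rt
Reagents that add atoms: methyltriphenylphosphonium bromide (C[P+](c1ccccc1)(c1ccccc1)c1ccccc1.[Br-])
Why: Wittig methylenation of the aldehyde, the extra base only holding the phenol as its phenoxide; no stereocentre is formed.

**Step 2**
Reactants: 2 4-methoxy-2-vinylphenol
Product: 3 4,4-dimethoxy-2-vinylcyclohexa-2,5-dien-1-one
Conditions: PhI(OAc)2 (1.1 equiv), MeOH, 0 °C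
Reagents that add atoms: methanol (CO)
Why: oxidative dearomatisation of a para-methoxyphenol (the phenoxenium ion is trapped by methanol at the para carbon) gives the quinone monoketal and fixes the C6 and C9 oxygens; no stereocentre.

**Step 3**
Reactants: 3 4,4-dimethoxy-2-vinylcyclohexa-2,5-dien-1-one
Product: 4 (5S)-4,4-dimethoxy-5-(prop-1-en-2-yl)-2-vinylcyclohex-2-en-1-one (7β-isopropenyl)
Conditions: CH2=C(CH3)B(pin) (2 equiv), [RhCl(C2H4)2]2 (2.5 mol %), (S)-BINAP (6 mol %), KOH (0.5 equiv), 1,4-dioxane/H2O 10:1, 40 °C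
Reagents that add atoms: 2-isopropenyl-4,4,5,5-tetramethyl-1,3,2-dioxaborolane (CC(=C)B1OC(C)(C)C(C)(C)O1)
Why: Hayashi–Miyaura rhodium-catalysed asymmetric 1,4-addition; the alkenyl–rhodium inserts the unsubstituted enone (β-carbon C7) in preference to the α-vinyl-substituted one, and the chiral bisphosphine fixes the C7 configuration in the insertion step.

**Step 4**
Reactants: 4 (5S)-4,4-dimethoxy-5-(prop-1-en-2-yl)-2-vinylcyclohex-2-en-1-one
Product: 6 6,6-dimethoxy-10β-methyl-5α,7β-di(prop-1-en-2-yl)-10α-vinylcyclohexan-9-one, via bromomagnesium dienolate 5 (not isolated)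
Conditions: CH2=C(CH3)MgBr (1.5 equiv), CuBr·SMe2 (20 mol %), THF, −78 °C; then CH3I (5 equiv), HMPA, −78 → 0 °C
Reagents that add atoms: isopropenylmagnesium bromide (CC(=C)[Mg]Br); iodomethane (CI)
Why: copper-catalysed conjugate addition with enolate alkylation (three-component coupling); isopropenyl adds to C5 by axial attack anti to the C7 substituent (the usual trans-3,5 outcome), and CH3I then alkylates the dienolate at its α-carbon C10 anti to the new C5 group, giving the quaternary centre with methyl β and vinyl α.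

**Step 5**
Reactants: 6 6,6-dimethoxy-10β-methyl-5α,7β-di(prop-1-en-2-yl)-10α-vinylcyclohexan-9-one
Product: 8 8α-hydroxy-6,6-dimethoxy-10β-methyl-5α,7β-di(prop-1-en-2-yl)-10α-vinylcyclohexan-9-one, via potassium enolate 7 (not isolated)
Conditions: KN(SiMe3)2 (1.2 equiv), THF, −78 °C; 2-(phenylsulfonyl)-3-phenyloxaziridine (1.4 equiv); then AcOH
Reagents that add atoms: 2-(phenylsulfonyl)-3-phenyloxaziridine (O=S(=O)(c1ccccc1)N1OC1c1ccccc1)
Why: Davis enolate hydroxylation; C8 is the only enolisable position of the C9 ketone, and the oxaziridine approaches anti to the neighbouring C7 isopropenyl and the axial C10 methyl, giving the 8α-alcohol trans to the C7 substituent.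

**Step 6**
Reactants: 8 8α-hydroxy-6,6-dimethoxy-10β-methyl-5α,7β-di(prop-1-en-2-yl)-10α-vinylcyclohexan-9-one
Product: 9 6,6-dimethoxy-10β-methyl-5α,7β-di(prop-1-en-2-yl)-10α-vinylcyclohexane-8α,9α-diol
Conditions: LiBH(s-Bu)3 (2.5 equiv), THF, −78 °C; then H2O
Reagents that add atoms: none
Why: bulky-hydride ketone reduction; axial approach to C9 on the α face is closed by the axial C5 isopropenyl, so hydride enters equatorially from the β face and gives the axial 9α-alcohol cis to 8α-OH.

**Step 7**
Reactants: 9 6,6-dimethoxy-10β-methyl-5α,7β-di(prop-1-en-2-yl)-10α-vinylcyclohexane-8α,9α-diol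
Product: 11 8α,9α-dihydroxyelema-1,3,11(12)-trien-6-one (5β-isopropenyl), via 5α-isopropenyl ketone 10 (not isolated)
Conditions: oxalic acid (0.5 equiv), THF/H2O 4:1, rt; then K2CO3 (0.3 equiv), MeOH, 0 °C
Reagents that add atoms: water (O)
Why: acid hydrolysis of the dimethyl ketal, then base equilibration α to the new ketone; the axial C5 isopropenyl, 1,3-diaxial to 9α-OH, epimerises to the equatorial β position cis to C7 under thermodynamic control, while kinetic α-protonation of the dienolate and allylic strain with quaternary C10 keep the alkene out of conjugation.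

**Step 8**
Reactants: 11 8α,9α-dihydroxyelema-1,3,11(12)-trien-6-one
Product: 15 9α-hydroxy-6-oxoelema-1,3,11(13)-trien-12,8α-olide, via cyclic selenite 12 (not isolated), via allylic triol 13 (not isolated), via lactol 14 (not isolated)
Conditions: SeO2 (0.6 equiv), pyridine (1 equiv), CH2Cl2, 35 °C; then TEMPO (0.2 equiv), PhI(OAc)2 (2.4 equiv), rt
Reagents that add atoms: selenium dioxide (O=[Se]=O)
Why: Proposed new method: the cis-8,9-diol condenses with SeO2 to cyclic selenite 12, which holds a tetravalent selenium Se=O enophile within reach of the C7 isopropenyl only, so an intramolecular ene reaction and [2,3]-sigmatropic shift (the accepted mechanism of SeO2 allylic oxidation, here made site-selective by the tether, the C5 isopropenyl beside the C6 ketone having no hydroxyl neighbour and meeting no free SeO2) give after hydrolysis the C12 alcohol 13; TEMPO/PhI(OAc)2 then oxidises this primary allylic alcohol, the aldehyde closes on the equatorial 8α-OH to lactol 14 and is oxidised on to the trans-fused α-methylene lactone with C7 and C8 unchanged; the closest known reactions are intermolecular SeO2 allylic hydroxylation and TEMPO/PhI(OAc)2 oxidative lactonisation of 1,4-diols.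

**Step 9**
Reactants: 15 9α-hydroxy-6-oxoelema-1,3,11(13)-trien-12,8α-olide
Product: 16 (1R)-1,2-epoxy-9α-hydroxy-6-oxoelema-3,11(13)-dien-12,8α-olide
Conditions: VO(Oi-Pr)3 (5 mol %), (R,R)-N,N′-dihydroxy-N,N′-bis(diphenylacetyl)cyclohexane-1,2-diamine (6 mol %), t-BuOOH (1.5 equiv), toluene, 0 °C
Reagents that add atoms: tert-butyl hydroperoxide (CC(C)(C)OO)
Why: hydroxyl-directed asymmetric epoxidation of a homoallylic alcohol with a pentavalent vanadium bishydroxamate catalyst; 9α-OH binds the metal and delivers the peroxide oxygen to the adjacent C10 vinyl only (the acrylate is electron-poor and the equatorial C5 isopropenyl is out of reach), and the chiral ligand decides the C1 face.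

**Step 10**
Reactants: 16 (1R)-1,2-epoxy-9α-hydroxy-6-oxoelema-3,11(13)-dien-12,8α-olide
Product: 17 (1R)-1,2-epoxy-6β,9α-dihydroxyelema-3,11(13)-dien-12,8α-olide
Conditions: NaBH4 (1.2 equiv), CeCl3·7H2O (1.2 equiv), MeOH, −78 °C
Reagents that add atoms: none
Why: Luche reduction is 1,2-selective and spares the α-methylene lactone and epoxide; the axial C10 methyl blocks the β (axial) trajectory, so hydride enters from the α face and gives the axial 6β-alcohol, as in 6-oxo steroids.

**Step 11**
Reactants: 17 (1R)-1,2-epoxy-6β,9α-dihydroxyelema-3,11(13)-dien-12,8α-olide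
Product: 18 (1R)-9α-angeloyloxy-1,2-epoxy-6β-hydroxyelema-3,11(13)-dien-12,8α-olide
Conditions: angelic acid (3 equiv), 2,4,6-Cl3C6H2COCl (3 equiv), Et3N (3 equiv), toluene, rt; then 17, 80 °C
Reagents that add atoms: angelic acid (C/C=C(/C)C(=O)O)
Why: Yamaguchi mixed-anhydride esterification run without DMAP to avoid angelate-to-tiglate isomerisation; 9α-OH is acylated in preference to 6β-OH, which is flanked by two branched carbons and is syn-axial to the C10 methyl.

**Step 12**
Reactants: 18 (1R)-9α-angeloyloxy-1,2-epoxy-6β-hydroxyelema-3,11(13)-dien-12,8α-olide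
Product: 19 target, (1R)-9α-angeloyloxy-1,2-epoxy-6β-hydroxy-15-oxoelema-3,11(13)-dien-12,8α-olide
Conditions: SeO2 (1.5 equiv), 1,4-dioxane/pyridine 20:1, 65 °C
Reagents that add atoms: selenium dioxide (O=[Se]=O)
Why: Riley-type SeO2 allylic oxidation (ene reaction, [2,3]-shift, further oxidation) of the only electron-rich alkene that carries allylic hydrogens converts the C5 isopropenyl methyl into the enal; no stereocentre is touched.

**Compound list**
1 | 2-hydroxy-5-methoxybenzaldehyde | COc1ccc(O)c(C=O)c1 | starting material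
2 | 4-methoxy-2-vinylphenol | COc1ccc(O)c(C=C)c1 | intermediate
3 | 4,4-dimethoxy-2-vinylcyclohexa-2,5-dien-1-one | C=CC1=CC(OC)(OC)C=CC1=O | intermediate
4 | (5S)-4,4-dimethoxy-5-(prop-1-en-2-yl)-2-vinylcyclohex-2-en-1-one | O=C1C[C@@H](C(C)=C)C(OC)(OC)C=C1C=C | intermediate
5 | bromomagnesium dienolate from isopropenyl addition to C5 of 4 | Br[Mg]OC1=C(C=C)[C@@H](C(C)=C)C(OC)(OC)[C@H](C(C)=C)C1 | intermediate
6 | 6,6-dimethoxy-10β-methyl-5α,7β-di(prop-1-en-2-yl)-10α-vinylcyclohexan-9-one | O=C1C[C@@H](C(C)=C)C(OC)(OC)[C@H](C(C)=C)[C@]1(C)C=C | intermediate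
7 | potassium C8–C9 enolate of 6 | [K+].[O-]C1=C[C@@H](C(C)=C)C(OC)(OC)[C@H](C(C)=C)[C@]1(C)C=C | intermediate
8 | 8α-hydroxy derivative of 6 | O=C1[C@H](O)[C@@H](C(C)=C)C(OC)(OC)[C@H](C(C)=C)[C@]1(C)C=C | intermediate
9 | 6,6-dimethoxy-10β-methyl-5α,7β-di(prop-1-en-2-yl)-10α-vinylcyclohexane-8α,9α-diol | O[C@@H]1[C@H](O)[C@@H](C(C)=C)C(OC)(OC)[C@H](C(C)=C)[C@]1(C)C=C | intermediate
10 | 8α,9α-dihydroxy-5α-isopropenyl-6-ketone (C5 epimer of 11) | O[C@@H]1[C@H](O)[C@@H](C(C)=C)C(=O)[C@H](C(C)=C)[C@]1(C)C=C | intermediate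
11 | 8α,9α-dihydroxyelema-1,3,11(12)-trien-6-one (5β,7β-diisopropenyl) | O[C@@H]1[C@H](O)[C@@H](C(C)=C)C(=O)[C@@H](C(C)=C)[C@]1(C)C=C | intermediate
12 | cyclic 8α,9α-selenite of 11 | O=[Se]1O[C@@H]2[C@H](O1)[C@@H](C(C)=C)C(=O)[C@@H](C(C)=C)[C@]2(C)C=C | intermediate
13 | 8α,9α,12-trihydroxyelema-1,3,11(13)-trien-6-one | O[C@@H]1[C@H](O)[C@@H](C(=C)CO)C(=O)[C@@H](C(C)=C)[C@]1(C)C=C | intermediate
14 | 9α-hydroxy-6-oxoelema-1,3,11(13)-triene 12,8α-lactol | C=C1C(O)O[C@@H]2[C@@H]1C(=O)[C@@H](C(C)=C)[C@](C)(C=C)[C@@H]2O | intermediate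
15 | 9α-hydroxy-6-oxoelema-1,3,11(13)-trien-12,8α-olide | C=C1C(=O)O[C@@H]2[C@@H]1C(=O)[C@@H](C(C)=C)[C@](C)(C=C)[C@@H]2O | intermediate
16 | (1R)-1,2-epoxy-9α-hydroxy-6-oxoelema-3,11(13)-dien-12,8α-olide | C=C1C(=O)O[C@@H]2[C@@H]1C(=O)[C@@H](C(C)=C)[C@](C)([C@@H]1CO1)[C@@H]2O | intermediate
17 | (1R)-1,2-epoxy-6β,9α-dihydroxyelema-3,11(13)-dien-12,8α-olide | C=C1C(=O)O[C@@H]2[C@@H]1[C@@H](O)[C@@H](C(C)=C)[C@](C)([C@@H]1CO1)[C@@H]2O | intermediate
18 | (1R)-9α-angeloyloxy-1,2-epoxy-6β-hydroxyelema-3,11(13)-dien-12,8α-olide | C=C1C(=O)O[C@@H]2[C@@H]1[C@@H](O)[C@@H](C(C)=C)[C@](C)([C@@H]1CO1)[C@@H]2OC(=O)/C(C)=C\C | intermediate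
19 | CNP0130022.2, (1R)-9α-angeloyloxy-1,2-epoxy-6β-hydroxy-15-oxoelema-3,11(13)-dien-12,8α-olide | C=C1C(=O)O[C@@H]2[C@@H]1[C@@H](O)[C@@H](C(=C)C=O)[C@](C)([C@@H]1CO1)[C@@H]2OC(=O)/C(C)=C\C | target

**Step count and risks**
Total steps: 12. Longest linear sequence: 12 steps (fully linear from 1).

Step 8 (the proposed new method) may fail to discriminate the two isopropenyl groups or may stall at the selenite. The fallback uses known chemistry and brings in the C12 oxygen at the carbon–carbon stage. It sets out from 3: the rhodium-catalysed addition of step 3 is run with 2-[3-(tert-butyldimethylsilyloxy)prop-1-en-2-yl]-4,4,5,5-tetramethyl-1,3,2-dioxaborolane and gives the silyloxy enone F1. The conditions of steps 4, 5, 6 and 7 then give in turn the methylated silyloxy ketone F2, the 8α-hydroxy silyloxy ketone F3, the silyloxy ketal diol F4 and the silyloxy 6-keto diol F5. Bu4NF in THF removes the silyl group and gives triol 13, where the fallback comes back to the route; TEMPO/PhI(OAc)2, as in the second half of step 8, then gives 15.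

Step 7 may fail because the β-hydroxy ketone can eliminate or undergo retro-aldol cleavage under base, or because an isopropenyl group may slip into conjugation. The fallback sets out from 9 and masks the diol first: 2,2-dimethoxypropane with PPTS gives the acetonide ketal F6. PPTS in wet acetone exchanges only the dimethyl ketal and gives the acetonide 5α-isopropenyl ketone F7. DBU in toluene epimerises C5 to the acetonide 5β-isopropenyl ketone F8, with no free β-hydroxyl present. Aqueous acetic acid removes the acetonide and the fallback comes back to the route at 11.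

Step 9 may fail because the substrate's own facial bias could override the ligand and give the C1 epimer. The fallback sets out from 15 and replaces catalyst-controlled epoxidation by resolution: VO(acac)2 with t-BuOOH and no chiral ligand gives 16 together with the 1S epoxide F9. Hydrolytic kinetic resolution with (R,R)-(salen)Co(OAc) and water (the antipode that consumes the 1S epoxide) converts F9 into the 1S diol F10. Chromatography then returns pure 16, where the fallback comes back to the route.

Further compounds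
F1 | step 8 | (5S)-5-[3-(tert-butyldimethylsilyloxy)prop-1-en-2-yl]-4,4-dimethoxy-2-vinylcyclohex-2-en-1-one | O=C1C[C@@H](C(=C)CO[Si](C)(C)C(C)(C)C)C(OC)(OC)C=C1C=C
F2 | step 8 | 12-silyloxy analogue of 6 | O=C1C[C@@H](C(=C)CO[Si](C)(C)C(C)(C)C)C(OC)(OC)[C@H](C(C)=C)[C@]1(C)C=C
F3 | step 8 | 12-silyloxy analogue of 8 | O=C1[C@H](O)[C@@H](C(=C)CO[Si](C)(C)C(C)(C)C)C(OC)(OC)[C@H](C(C)=C)[C@]1(C)C=C
F4 | step 8 | 12-silyloxy analogue of 9 | O[C@@H]1[C@H](O)[C@@H](C(=C)CO[Si](C)(C)C(C)(C)C)C(OC)(OC)[C@H](C(C)=C)[C@]1(C)C=C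
F5 | step 8 | 12-silyloxy analogue of 11 | O[C@@H]1[C@H](O)[C@@H](C(=C)CO[Si](C)(C)C(C)(C)C)C(=O)[C@@H](C(C)=C)[C@]1(C)C=C
F6 | step 7 | 8α,9α-acetonide of 9 | CC1(C)O[C@@H]2[C@H](O1)[C@@H](C(C)=C)C(OC)(OC)[C@H](C(C)=C)[C@]2(C)C=C
F7 | step 7 | 8α,9α-acetonide of 10 | CC1(C)O[C@@H]2[C@H](O1)[C@@H](C(C)=C)C(=O)[C@H](C(C)=C)[C@]2(C)C=C
F8 | step 7 | 8α,9α-acetonide of 11 | CC1(C)O[C@@H]2[C@H](O1)[C@@H](C(C)=C)C(=O)[C@@H](C(C)=C)[C@]2(C)C=C
F9 | step 9 | (1S)-1,2-epoxy-9α-hydroxy-6-oxoelema-3,11(13)-dien-12,8α-olide | C=C1C(=O)O[C@@H]2[C@@H]1C(=O)[C@@H](C(C)=C)[C@](C)([C@H]1CO1)[C@@H]2O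
F10 | step 9 | (1S)-1,2,9α-trihydroxy-6-oxoelema-3,11(13)-dien-12,8α-olide | C=C1C(=O)O[C@@H]2[C@@H]1C(=O)[C@@H](C(C)=C)[C@](C)([C@H](O)CO)[C@@H]2O
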